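The numbers in the tables are calculated on assumed constants; the scatter is artificial.

4 questions came before the meeting, all on the south flask, followed so far to 10.0 min and to be read at 30 min. X is the substrate, G the reagent, and L, E and J its mono, bis and tris adducts.

| setting | south | north-west | flask |
|---|---|---|---|
| X | 0.050 M | 0.10 M | 0.050 M |
| G | 0.075 M | 0.075 M | 0.0750 M |
| remark | the very flask that is asked about, followed so far | run made earlier |  |
| time |  |  | 30 min |

- south (time / min: X / %, L / %): 0.667: 97, 5; 1.33: 97, 7; 2.50: 94, 9; 5.00: 84, 14; 10.0: 75, 22
- north-west (time / min: X / %, L / %): 1.00: 97, 2; 3.00: 93, 7; 6.00: 84, 16; 8.00: 79, 20; 12.0: 75, 23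

(readings scatter by 1.5 percentage points)

1. how much X there is at 30 min, in percent of the X charged
2. how much L there is at 30 min, in percent of the X charged
3. how much E there is at 30 min, in percent of the X charged
4. how much J there is at 30 min, in percent of the X charged

- what was read earlier has a scatter of 1.5 percentage points, one standard deviation

The minute-taker proposed one quantity for X: the half-life τ, the time in which X halves with G treated as standing still, a pseudo-first-order half-life. From the south reading of 75% at 10.0 min he made τ 24.1 min. He noted that the north-west run, with twice the X at equal G, read 75% at 12.0 min, so he took the percent lost as nearly independent of X. He assumed that τ goes inversely with G, which these runs do not test, since both were charged with 0.075 M. Carried to 30 min, τ gave him 42.2% of X.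

The forecaster argued for a higher X, integrating with G falling and scaling the steps statistically: X 48%, L 39.5%, E 11%, J 1.2%. Of that scaling the forecaster said: “This is an assumption, not something measured”.

The flask gives X 45.7%, L 32.3%, E 2.52% and J 0.0891%.

    X + G → L (k = 0.450 /M/min)
    L → D (k = 0.0120 /min)
    G + L → E (k = 0.0660 /M/min)
    G + E → J (k = 0.0520 /M/min)
    L → Z (k = 0.0150 /min)

The carried τ of 24.1 min, read from the south run, is shorter than the half-lives of L in this flask at 10.4 min by its steps to the other products Z, 46 min, and D, 58 min, and at that time L is made 2.83 times faster than it is used up, each step taken net. By 30.0 min that ratio has come down to 0.984, with Z at 10.8% and D at 8.62% beside L.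

For the neighbour flask charged with 0.19 M of G, τ scaled by the charge is 9.51 min, which gives 11.2% of X at 30 min. The computed neighbour holds 12.1% of X and 42.8% of L.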